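Ring B of the target (O1–C2–C3–C3a–C7a) holds its ring oxygen and a tertiary carbinol on neighbouring carbons, C2 and the exocyclic CMe2. This is the footprint of a 1,2-oxygen shift, so ring B is traced back to a 2,2-dimethylchroman-3-yl mesylate. The precursor is one bis-chromene, epoxidised twice by a single Jacobsen–Katsuki catalyst, then hydrogenolysed and mesylated. Buffered solvolysis contracts both pyrans to hydroxyisopropyl-dihydrofurans with inversion. The C2 substituent then steers dearomative prenylation at C3a. The second dihydrofuran, by then a vinylogous ester of the triketone, is opened by its own alkoxide to the side-chain epoxide.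

Key step: step 6

Remark on the chemistry: ring A atoms carry the 1-benzofuran numbers of the target (C3a, C4, C5, C6, C7, C7a). Ring B is O1–C2–C3–C3a–C7a. Ring C is the second oxygen ring of the intermediates, with its O on C6 and its CH2 on C7. The β-triketone is drawn in the enol form of the target SMILES, and its tautomers interconvert freely.

Step 1
Reactants: 1 phloroglucinol; 2 isobutyryl chloride
Product: 3 phlorisobutyrophenone
Conditions: AlCl3 (3 equiv), CH2Cl2–MeNO2, 0 → 40 °C; aq. HCl work-up
Reagents that add atoms: none
Why: Friedel–Crafts C-acylation of the symmetrical triphenol should stop at the mono-ketone, because the chelated acyl group deactivates the ring toward a second acylation; no stereocenter is formed.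

Step 2
Reactants: 3 phlorisobutyrophenone; 4 3-methylbut-2-enal (2.5 equiv)
Product: 5 bis-chromene 1-(5-hydroxy-2,2,8,8-tetramethyl-2H,8H-pyrano[2,3-f]chromen-6-yl)-2-methylpropan-1-one
Conditions: ethylenediammonium diacetate (20 mol %), xylene, 140 °C
Reagents that add atoms: none
Why: Two condensation/dehydration/oxa-6π-electrocyclisation sequences (chromenylation) take the two free ring carbons while the hydroxyl that is hydrogen-bonded to the ketone stays out, so one pyran oxygen ends para and the other ortho to the acyl group, as rings B and C require.

Step 3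
Reactants: 5 bis-chromene
Product: 6 (3R,4R,9R,10R)-3,4:9,10-bis-epoxide of 5
Conditions: (R,R)-Mn(salen)Cl [salen = dianion of N,N'-bis(3,5-di-tert-butylsalicylidene)-1,2-cyclohexanediamine] (10 mol %), NMO (10 equiv), mCPBA (2.5 equiv), CH2Cl2, −78 °C; cold aq. NaOH wash, crude product used at once
Reagents that add atoms: mCPBA (3-chloroperbenzoic acid), O=C(OO)c1cccc(Cl)c1
Why: In the Jacobsen–Katsuki epoxidation the cis-alkenes of 2,2-dimethylchromenes are the privileged substrates; the (R,R) catalyst should deliver oxygen to the same local face of both alkenes (all four centres R), and the double reaction should statistically enrich the major diastereomer in one enantiomer.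

Step 4
Reactants: 6 bis-epoxide
Product: 7 (3R,9R)-bis-chromanol 1-[(3R,9R)-3,5,9-trihydroxy-2,2,8,8-tetramethyl-3,4,9,10-tetrahydro-2H,8H-pyrano[2,3-f]chromen-6-yl]-2-methylpropan-1-one
Conditions: H2 (1 atm), Pd/C (10 wt %), EtOAc, Et3N (1 vol %), 23 °C
Reagents that add atoms: none
Why: Hydrogenolysis of benzylic epoxides breaks only the benzylic C4–O and C10–O bonds, so the carbinol carbons C3 and C9 keep their R configuration, and the hindered chelated aryl ketone should survive.

Step 5
Reactants: 7 bis-chromanol
Product: 8 (3R,9R)-bis(methanesulfonate) of 7
Conditions: MsCl (2.2 equiv), Et3N (3 equiv), CH2Cl2, −20 → 0 °C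
Reagents that add atoms: methanesulfonyl chloride, CS(=O)(=O)Cl
Why: O-sulfonylation through sulfene takes both secondary alcohols with retention, while the chelated phenol, flanked on both sides, is expected to react more slowly.

Step 6
Reactants: 8 bis-mesylate
Product: 9 benzodifuran 1-[(2S,7S)-4-hydroxy-2,7-bis(2-hydroxypropan-2-yl)-2,3,7,8-tetrahydrobenzo[1,2-b:3,4-b']difuran-5-yl]-2-methylpropan-1-one
Conditions: H2O–1,4-dioxane 1:1, 2,6-lutidine (3 equiv), 95 °C
Reagents that add atoms: water, O
Why: Each mesylate ionises from the half-chair in which the C–OMs bond is pseudo-equatorial and antiperiplanar to the ring O–CMe2 bond; the pyran oxygen attacks the carbinol carbon from the rear (3-exo-tet) to give a bridged oxiranium ion, the O–CMe2 bond breaks, and water quenches the tertiary cationic centre, so each six-membered ring becomes a five-membered ring that carries C(CH3)2OH. The closest known reaction type is the 1,2-oxygen-shift ring contraction of chroman-3-yl and flavan-3-yl sulfonates, and of pyranose 2-sulfonates or 2-diazonium ions to 2,5-anhydro sugars. Rings B and C both close through this 3-exo-tet/ring-opening relay, a net 1,2-shift and not a fresh cyclisation, so each oxygen stays on the aryl carbon where chromenylation placed it and the regiochemistry (O para to the acyl group in ring B, ortho in ring C) cannot drift. The two new stereocentres (C2 of ring B and its counterpart in ring C) arise by inversion of the catalyst-set R carbinols and should both be S. The step needs oxygen migration to win over methyl migration, participation of the electron-rich neighbouring ring carbon, direct hydrolysis and proton loss; the tertiary character of the developing cation, the strain of the alternative spiro-cyclopropane ion and the water-rich, buffered medium should secure this.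

Step 7
Reactants: 9 benzodifuran; 10 prenyl bromide (1-bromo-3-methylbut-2-ene)
Product: 12 tricyclic dienone (2S,3aS,7S)-2,7-bis(2-hydroxypropan-2-yl)-3a-(3-methylbut-2-en-1-yl)-5-(2-methylpropanoyl)-2,3,7,8-tetrahydrobenzo[1,2-b:3,4-b']difuran-4(3aH)-one, via sodium phenoxide 11 (not isolated)
Conditions: NaH (1.0 equiv), toluene, 0 °C; then 10 (1.2 equiv), 0 → 23 °C
Reagents that add atoms: none
Why: In this alkylative dearomatisation of an acylphloroglucinol-type phenoxide, the contact ion pair in toluene should deliver the allylic halide to the ortho carbon C3a rather than to oxygen or to the para carbon, and attack anti to the C2 hydroxyisopropyl group of ring B sets the quaternary centre trans to it (same spatial arrangement as 3aR in the target; the descriptor reads S here because C4 is a ketone).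

Step 8
Reactants: 12 tricyclic dienone
Product: 14 target (2S,3aR)-7-{[(2R)-3,3-dimethyloxiran-2-yl]methyl}-4-hydroxy-2-(2-hydroxypropan-2-yl)-3a-(3-methylbut-2-en-1-yl)-5-(2-methylpropanoyl)-3,3a-dihydro-1-benzofuran-6(2H)-one, via potassium enolate 13 (not isolated)
Conditions: KHMDS (1.05 equiv), THF, −78 → 0 °C; then aq. NH4Cl, 0 °C
Reagents that add atoms: none
Why: Proposed new method: the tertiary alkoxide beside ring C displaces the secondary C–O bond of that ring in a 3-exo-tet SN2 step with inversion (S to R), the nucleofuge being the β-triketone enolate on C6 (conjugate acid about as strong as a carboxylic acid), whose stabilisation in an aprotic medium should outweigh the oxirane strain; ring B should stay closed because its oxygen could leave only as a less stabilised extended enolate and, once ring C has opened, only from an anion; the closest known reaction types are the Williamson-type oxirane closure of β-hydroxy sulfonates and the alkoxide-induced cleavage of β-aryloxy alcohols to oxiranes and phenoxides.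

Compound list
1 | phloroglucinol | Oc1cc(O)cc(O)c1 | starting material
2 | isobutyryl chloride | CC(C)C(=O)Cl | starting material
3 | phlorisobutyrophenone | CC(C)C(=O)c1c(O)cc(O)cc1O | intermediate
4 | 3-methylbut-2-enal | CC(C)=CC=O | starting material
5 | bis-chromene | CC(C)C(=O)c1c(O)c2C=CC(C)(C)Oc2c2C=CC(C)(C)Oc12 | intermediate
6 | (3R,4R,9R,10R)-bis-epoxide | CC(C)C(=O)c1c(O)c2[C@H]3O[C@H]3C(C)(C)Oc2c2[C@H]3O[C@H]3C(C)(C)Oc12 | intermediate
7 | (3R,9R)-bis-chromanol | CC(C)C(=O)c1c(O)c2C[C@@H](O)C(C)(C)Oc2c2C[C@@H](O)C(C)(C)Oc12 | intermediate
8 | (3R,9R)-bis-mesylate | CC(C)C(=O)c1c(O)c2C[C@@H](OS(C)(=O)=O)C(C)(C)Oc2c2C[C@@H](OS(C)(=O)=O)C(C)(C)Oc12 | intermediate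
9 | (2S,7S)-benzodifuran triol | CC(C)C(=O)c1c(O)c2C[C@@H](C(C)(C)O)Oc2c2C[C@@H](C(C)(C)O)Oc12 | intermediate
10 | prenyl bromide | CC(C)=CCBr | starting material
11 | sodium phenoxide of 9 | CC(C)C(=O)c1c([O-])c2C[C@@H](C(C)(C)O)Oc2c2C[C@@H](C(C)(C)O)Oc12.[Na+] | intermediate
12 | (2S,3aS,7S)-tricyclic dienone | CC(C)=CC[C@]12C[C@@H](C(C)(C)O)OC1=C1C[C@@H](C(C)(C)O)OC1=C(C(=O)C(C)C)C2=O | intermediate
13 | potassium enolate of 14 | CC(C)=CC[C@]12C[C@@H](C(C)(C)O)OC1=C(C[C@H]1OC1(C)C)C(=O)C(C(=O)C(C)C)=C2[O-].[K+] | intermediate
14 | CNP0395488.1 | CC(C)=CC[C@]12C[C@@H](C(C)(C)O)OC1=C(C[C@H]1OC1(C)C)C(=O)C(C(=O)C(C)C)=C2O | target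

Total step count: 8. Longest linear sequence: 8 (steps 1–8).

Steps most likely to fail

Step 8. The alkoxide beside ring B may open ring B instead of ring C. Base-induced elimination along the C7 side chain may compete. The enolate may also close back onto the new oxirane during the quench. The fallback sets out from 12 and uses known chemistry only. Aqueous LiOH in THF at 0 °C saponifies the doubly activated vinylogous ester at C6 by addition–elimination and gives the triketone with an (S)-2,3-dihydroxy-3-methylbutyl side chain F1. MsCl with 2,4,6-collidine at −20 °C takes the only secondary alcohol and gives the hydroxy mesylate F2. NaH (2 equiv) in THF at −40 °C then closes the oxirane with inversion, and the route is rejoined at 14.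

Step 7. Alkylation at oxygen, at the para ring carbon C7 or at the acyl-bearing carbon C5 may compete, and the facial selectivity at C3a may be poor. The fallback sets out from 9 and replaces the intermolecular alkylation by an intramolecular [3,3] delivery that can reach ortho carbons only. Copper-catalysed O-alkylation with 3-chloro-3-methylbut-1-yne (CuCl2 cat., DBU, MeCN, 0 °C) gives the aryl 1,1-dimethylpropargyl ether F3. Semi-hydrogenation (H2, Pd/CaCO3 poisoned with Pb(OAc)2, quinoline) gives the aryl 1,1-dimethylallyl ether F4. A dearomatising aromatic Claisen rearrangement in toluene at 80–110 °C moves the prenyl unit to C3a anti to the C2 substituent, and the route is rejoined at 12.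

Step 6. Proton loss from the tertiary cationic centre may outrun capture by water, and hydrolysis without rearrangement or methyl and aryl participation may erode the oxygen shift. The fallback sets out from 8 and no longer relies on water capture. The same oxygen shift is run in dry HFIP with 2,6-di-tert-butylpyridine at 60 °C and driven on purpose to proton loss, giving the ring-contracted (2S,7S)-bis(isopropenyl)benzodifuran F5. A double Mukaiyama hydration (Co(acac)2, PhSiH3, O2, THF; then PPh3) installs both tertiary alcohols at a stage where no other alkene is present, and the route is rejoined at 9.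

Further compounds
F1 | step 8 | triketone with (S)-2,3-dihydroxy-3-methylbutyl side chain at C7 | CC(C)=CC[C@]12C[C@@H](C(C)(C)O)OC1=C(C[C@H](O)C(C)(C)O)C(=O)C(C(=O)C(C)C)=C2O
F2 | step 8 | secondary (S)-mesylate of F1 | CC(C)=CC[C@]12C[C@@H](C(C)(C)O)OC1=C(C[C@H](OS(C)(=O)=O)C(C)(C)O)C(=O)C(C(=O)C(C)C)=C2O
F3 | step 7 | aryl 1,1-dimethylpropargyl ether of 9 | CC(C)C(=O)c1c(OC(C)(C)C#C)c2C[C@@H](C(C)(C)O)Oc2c2C[C@@H](C(C)(C)O)Oc12
F4 | step 7 | aryl 1,1-dimethylallyl ether of 9 | CC(C)C(=O)c1c(OC(C)(C)C=C)c2C[C@@H](C(C)(C)O)Oc2c2C[C@@H](C(C)(C)O)Oc12
F5 | step 6 | (2S,7S)-bis(isopropenyl)benzodifuran | CC(C)C(=O)c1c(O)c2C[C@@H](C(C)=C)Oc2c2C[C@@H](C(C)=C)Oc12
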